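**Plan**

- Cuts (labdane numbering): the C18 acetate goes back to a silyl ether; C12–C13 is cut as an sp3–sp2 zinc coupling with an E-enol triflate; C8=C17 and C6=C7 go back to an 8-ketone (Wittig, Saegusa–Ito).
- Enabling feature: the C8 carbonyl carbon of ring B (later the exocyclic C8=C17 methylene) and the C12 ester carbon are 1,4-related through C8–C9–C11–C12. This dissonant pair is cut at C8–C9 with reversed polarity: an aldehyde-derived acyl anion at C8 adds to C9 of an E-enoate on C10 and closes ring B.
- Forward order: ring A first, as a cyclohexenone from 2-methyl-3-silyloxypropanal and ethyl vinyl ketone; allyl to C5 and hydroxymethyl to C10; the C1 carbonyl is deleted; the two arms become the C9=C11 enoate and the C6–C7–C8 aldehyde; ring B closes; then diene, side chain, acetate.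
- Stereochemistry: C4 from the chiral amine catalyst; C5 by allyl addition anti to the bulky silyloxymethyl arm; C10 by formaldehyde capture anti to the allyl group; C9 by equilibration next to the C8 ketone on the trans-decalin; both E-alkenes from a stabilised ylide and a stereoretentive coupling.

Key step: step 11

Remark: ring A is C1–C5/C10 and ring B is C5–C10; the target is taken as the ent-labdane drawn, with the acetoxymethyl arm on C4 cis to H-5. An achiral diol replaces a chiral hydroxy ester as the C4 source because the α-centre becomes trigonal in the enamine of step 3. The sense of induction in step 3 is assumed from the enamine model and has to be confirmed on compound 6.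

**Route**

Step 1
Reactants: 1 2-methylpropane-1,3-diol
Product: 2 3-[(tert-butyldiphenylsilyl)oxy]-2-methylpropan-1-ol (racemic)
Conditions: t-BuPh2SiCl (1 equiv), diol (3 equiv), imidazole, CH2Cl2, 0 °C to rt
Reagents that add atoms: tert-butyl(chloro)diphenylsilane, CC(C)(C)[Si](Cl)(c1ccccc1)c1ccccc1
Why: Silyl ether formation with the diol in threefold excess should give the mono-ether almost exclusively (statistical monoprotection), the water-soluble excess diol being washed out; the stereocentre formed is racemic and is erased in step 3.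

Step 2
Reactants: 2 3-[(tert-butyldiphenylsilyl)oxy]-2-methylpropan-1-ol
Product: 3 3-[(tert-butyldiphenylsilyl)oxy]-2-methylpropanal (racemic)
Conditions: Dess–Martin periodinane, NaHCO3, CH2Cl2, 0 °C to rt
Reagents that add atoms: none
Why: Dess–Martin oxidation under bicarbonate buffering should stop at the aldehyde and avoid β-elimination of the silyloxy group; the α-centre stays racemic, which is of no consequence.

Step 3
Reactants: 3 3-[(tert-butyldiphenylsilyl)oxy]-2-methylpropanal; 4 pent-1-en-3-one (ethyl vinyl ketone)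
Product: 6 (4S)-4-{[(tert-butyldiphenylsilyl)oxy]methyl}-2,4-dimethylcyclohex-2-en-1-one, via keto aldehyde 5 (not isolated)
Conditions: (S)-N-(4-dodecylbenzenesulfonyl)pyrrolidine-2-carboxamide (20 mol %), BnNH2 (1 equiv), 4 Å MS, ClCH2CH2Cl, rt to 50 °C
Reagents that add atoms: none
Why: Enamine-mediated Michael addition of the α-branched aldehyde to the vinyl ketone followed by amine-promoted intramolecular aldol condensation (organocatalytic Robinson-type annulation) should close ring A; the quaternary centre C4 is set in the Michael step, in which the enamine places the bulky silyloxymethyl arm anti to nitrogen and the sulfonamide N–H steers the enone to one face, the catalyst antipode being the one that leads to the (S)-centre.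

Step 4
Reactants: 6 (4S)-4-{[(tert-butyldiphenylsilyl)oxy]methyl}-2,4-dimethylcyclohex-2-en-1-one; 7 allyltrimethylsilane
Product: 9 (2R,3R,4S)-4-{[(tert-butyldiphenylsilyl)oxy]methyl}-2-(hydroxymethyl)-2,4-dimethyl-3-(prop-2-en-1-yl)cyclohexan-1-one, via titanium enolate 8 (not isolated)
Conditions: TiCl4 (1.2 equiv), CH2Cl2, −78 °C; then CH2O (gas from cracked paraformaldehyde, excess), −78 to −40 °C; aq NaHCO3
Reagents that add atoms: formaldehyde, C=O
Why: Hosomi–Sakurai conjugate allylation followed by aldol capture of the regiodefined trichlorotitanium enolate with monomeric formaldehyde should set C5 and C10 in one flask: the allyl group is expected to add axially to C5 anti to the bulky tert-butyldiphenylsilyloxymethyl arm of C4 and so cis to the C4 methyl, and formaldehyde should then enter C10 anti to the pseudo-axial allyl group, which gives the trans C5/C10 arrangement.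

Step 5
Reactants: 9 (2R,3R,4S)-4-{[(tert-butyldiphenylsilyl)oxy]methyl}-2-(hydroxymethyl)-2,4-dimethyl-3-(prop-2-en-1-yl)cyclohexan-1-one
Product: 10 4-methylbenzenesulfonohydrazone of ketone 9
Conditions: TsNHNH2 (1.5 equiv), AcOH (cat), EtOH, 60 °C
Reagents that add atoms: 4-methylbenzenesulfonohydrazide, Cc1ccc(cc1)S(=O)(=O)NN
Why: Acid-catalysed condensation with tosylhydrazide (hydrazone formation) is feasible at this 2,2-disubstituted cyclohexanone and, being run under mildly acidic conditions, avoids retro-aldol loss of the hydroxymethyl group; no stereocentre is affected.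

Step 6
Reactants: 10 4-methylbenzenesulfonohydrazone of ketone 9
Product: 11 [(1R,2S,3S)-3-{[(tert-butyldiphenylsilyl)oxy]methyl}-1,3-dimethyl-2-(prop-2-en-1-yl)cyclohexyl]methanol
Conditions: catecholborane (3 equiv), CHCl3, 0 °C to rt; then NaOAc·3H2O, reflux
Reagents that add atoms: none
Why: Hydride transfer from catecholborane to the C=N bond, loss of sulfinate and extrusion of dinitrogen from the resulting diazene (Caglioti reduction, catecholborane variant) should replace the C1 carbonyl by a methylene group without touching the terminal alkene, the silyl ether or the adjacent quaternary centre.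

Step 7
Reactants: 11 [(1R,2S,3S)-3-{[(tert-butyldiphenylsilyl)oxy]methyl}-1,3-dimethyl-2-(prop-2-en-1-yl)cyclohexyl]methanol
Product: 12 (1R,2R,3S)-3-{[(tert-butyldiphenylsilyl)oxy]methyl}-1,3-dimethyl-2-(prop-2-en-1-yl)cyclohexane-1-carbaldehyde
Conditions: Dess–Martin periodinane, NaHCO3, CH2Cl2, rt
Reagents that add atoms: none
Why: Dess–Martin oxidation of the neopentyl alcohol should give the C9 aldehyde, which cannot enolise or epimerise because C10 is quaternary.

Step 8
Reactants: 12 (1R,2R,3S)-3-{[(tert-butyldiphenylsilyl)oxy]methyl}-1,3-dimethyl-2-(prop-2-en-1-yl)cyclohexane-1-carbaldehyde; 13 methyl (triphenylphosphoranylidene)acetate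
Product: 14 methyl (2E)-3-[(1S,2S,3S)-3-{[(tert-butyldiphenylsilyl)oxy]methyl}-1,3-dimethyl-2-(prop-2-en-1-yl)cyclohexyl]prop-2-enoate
Conditions: toluene, 90 °C
Reagents that add atoms: none
Why: Wittig olefination with the stabilised ylide should convert the hindered, non-enolisable aldehyde on heating into the E-enoate, the E geometry following from reversible oxaphosphetane formation with ester-stabilised ylides.

Step 9
Reactants: 14 methyl (2E)-3-[(1S,2S,3S)-3-{[(tert-butyldiphenylsilyl)oxy]methyl}-1,3-dimethyl-2-(prop-2-en-1-yl)cyclohexyl]prop-2-enoate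
Product: 16 methyl (2E)-3-[(1S,2S,3S)-3-{[(tert-butyldiphenylsilyl)oxy]methyl}-2-(3-hydroxypropyl)-1,3-dimethylcyclohexyl]prop-2-enoate, via alkylborane 15 (not isolated)
Conditions: 9-BBN (1.5 equiv), THF, 0 °C to rt; then NaBO3·4H2O, H2O, rt
Reagents that add atoms: sodium perborate tetrahydrate (NaBO3·4H2O, source of the hydroxyl oxygen), [Na+].[Na+].O[B-]1(O)OO[B-](O)(O)OO1
Why: Hydroboration–oxidation: 9-BBN should add only to the monosubstituted alkene with boron at the terminus and leave the hindered, electron-poor enoate alone, and perborate oxidises the C–B bond under nearly neutral conditions that do not harm the ester.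

Step 10
Reactants: 16 methyl (2E)-3-[(1S,2S,3S)-3-{[(tert-butyldiphenylsilyl)oxy]methyl}-2-(3-hydroxypropyl)-1,3-dimethylcyclohexyl]prop-2-enoate
Product: 17 methyl (2E)-3-[(1S,2S,3S)-3-{[(tert-butyldiphenylsilyl)oxy]methyl}-1,3-dimethyl-2-(3-oxopropyl)cyclohexyl]prop-2-enoate
Conditions: Dess–Martin periodinane, NaHCO3, CH2Cl2, rt
Reagents that add atoms: none
Why: Dess–Martin oxidation should deliver the C8 aldehyde under neutral conditions, so that neither the enoate nor the α-methylene of the new aldehyde is disturbed.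

Step 11
Reactants: 17 methyl (2E)-3-[(1S,2S,3S)-3-{[(tert-butyldiphenylsilyl)oxy]methyl}-1,3-dimethyl-2-(3-oxopropyl)cyclohexyl]prop-2-enoate
Product: 18 methyl 2-[(1S,4aS,5S,8aR)-5-{[(tert-butyldiphenylsilyl)oxy]methyl}-5,8a-dimethyl-2-oxodecahydronaphthalen-1-yl]acetate
Conditions: 2-(pentafluorophenyl)-6,7-dihydro-5H-pyrrolo[2,1-c][1,2,4]triazol-2-ium tetrafluoroborate (20 mol %), KN(SiMe3)2 (18 mol %), toluene, rt to 60 °C; then DBU (0.2 equiv), rt
Reagents that add atoms: none
Why: Deprotonation of the triazolium salt gives a carbene that adds to the C8 aldehyde; proton transfer produces the Breslow enaminol, an acyl-anion equivalent, which adds in conjugate fashion to C9 of the enoate, and proton transfer with expulsion of the carbene releases the C8 ketone and returns the catalyst. The closest known reaction type is the azolium-carbene-catalysed intramolecular Stetter reaction of aliphatic aldehydes tethered to enoates, which gives cyclohexanones carrying an acetic ester arm. Ring B closes in a 6-exo-trig mode by formation of the C8–C9 bond through a chair-like arrangement in which the C5 propanal chain and the C10 enoate are both equatorial on ring A, so the preset trans C5/C10 relationship becomes the trans ring fusion. The only new stereocentre, C9, lies next to the new ketone and is brought by DBU-mediated enolisation to the equatorial CH2CO2Me arm (cis to the C10 methyl), the controlling element being the rigid trans-decalin. The selectivity needed is 1,4-addition in preference to aldol or acyloin self-condensation of the enolisable aldehyde; it is secured by the intramolecular six-membered closure, the substoichiometric base and the absence of any other acceptor, while the hindrance of C9 beside quaternary C10 is met with an electron-poor N-pentafluorophenyl catalyst and moderate heating.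

Step 12
Reactants: 18 methyl 2-[(1S,4aS,5S,8aR)-5-{[(tert-butyldiphenylsilyl)oxy]methyl}-5,8a-dimethyl-2-oxodecahydronaphthalen-1-yl]acetate
Product: 20 methyl 2-[(1S,4aS,5S,8aR)-5-{[(tert-butyldiphenylsilyl)oxy]methyl}-5,8a-dimethyl-2-oxo-1,2,4a,5,6,7,8,8a-octahydronaphthalen-1-yl]acetate, via silyl enol ether 19 (not isolated)
Conditions: LiN(i-Pr)2 (1.1 equiv), Me3SiCl, THF, −78 °C; then Pd(OAc)2 (1.1 equiv), MeCN, rt
Reagents that add atoms: none
Why: Saegusa–Ito oxidation: kinetic deprotonation with internal silyl quench should occur at the C7 methylene (more acidic than the ester α-protons and far more accessible than H-9 beside quaternary C10), and Pd(OAc)2 then converts the silyl enol ether into the C6=C7 enone by β-hydride elimination from the palladium enolate, leaving C5 and C9 untouched.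

Step 13
Reactants: 20 methyl 2-[(1S,4aS,5S,8aR)-5-{[(tert-butyldiphenylsilyl)oxy]methyl}-5,8a-dimethyl-2-oxo-1,2,4a,5,6,7,8,8a-octahydronaphthalen-1-yl]acetate
Product: 21 methyl 2-[(1R,4aS,5S,8aS)-5-{[(tert-butyldiphenylsilyl)oxy]methyl}-5,8a-dimethyl-2-methylidene-1,2,4a,5,6,7,8,8a-octahydronaphthalen-1-yl]acetate
Conditions: Ph3PCH3Br (1.5 equiv), KOt-Bu (1.4 equiv), THF, 0 °C to rt
Reagents that add atoms: methyltriphenylphosphonium bromide, C[P+](c1ccccc1)(c1ccccc1)c1ccccc1.[Br-]
Why: Wittig methylenation of the C8 ketone with the non-stabilised ylide should give the 6,8(17)-diene, the ester being far less electrophilic than the ketone and C9 keeping its equatorial arm because that is the thermodynamically preferred configuration even if the ketone enolises reversibly.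

Step 14
Reactants: 21 methyl 2-[(1R,4aS,5S,8aS)-5-{[(tert-butyldiphenylsilyl)oxy]methyl}-5,8a-dimethyl-2-methylidene-1,2,4a,5,6,7,8,8a-octahydronaphthalen-1-yl]acetate
Product: 22 2-[(1R,4aS,5S,8aS)-5-{[(tert-butyldiphenylsilyl)oxy]methyl}-5,8a-dimethyl-2-methylidene-1,2,4a,5,6,7,8,8a-octahydronaphthalen-1-yl]ethan-1-ol
Conditions: i-Bu2AlH (2.5 equiv), CH2Cl2, −78 to 0 °C; aq potassium sodium tartrate
Reagents that add atoms: none
Why: Reduction of the methyl ester by i-Bu2AlH (aluminium hydride reduction) should give the C12 primary alcohol without touching the diene or the silyl ether.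

Step 15
Reactants: 22 2-[(1R,4aS,5S,8aS)-5-{[(tert-butyldiphenylsilyl)oxy]methyl}-5,8a-dimethyl-2-methylidene-1,2,4a,5,6,7,8,8a-octahydronaphthalen-1-yl]ethan-1-ol
Product: 23 (1R,4aS,5S,8aS)-5-{[(tert-butyldiphenylsilyl)oxy]methyl}-1-(2-iodoethyl)-5,8a-dimethyl-2-methylidene-1,2,4a,5,6,7,8,8a-octahydronaphthalene
Conditions: PPh3, imidazole, I2 (premixed), CH2Cl2, 0 °C to rt
Reagents that add atoms: iodine, II
Why: Appel-type iodination with the preformed phosphine–iodine–imidazole reagent should replace the primary hydroxyl by iodide through SN2 displacement of the alkoxyphosphonium ion, with no free iodine left to attack the diene.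

Step 16
Reactants: 24 methyl 3-oxobutanoate (methyl acetoacetate)
Product: 25 methyl (2E)-3-{[(trifluoromethyl)sulfonyl]oxy}but-2-enoate
Conditions: Tf2O (1.5 equiv), aq Me4NOH (25 wt %), toluene, 5 °C
Reagents that add atoms: trifluoromethanesulfonic anhydride, O=S(=O)(OS(=O)(=O)C(F)(F)F)C(F)(F)F
Why: O-Sulfonylation of the ammonium enolate of the β-keto ester (enol triflate formation) should give the E-isomer, since the non-chelating tetramethylammonium counter-ion lets the enolate adopt the geometry with the ester group and the enolate oxygen anti.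

Step 17
Reactants: 23 (1R,4aS,5S,8aS)-5-{[(tert-butyldiphenylsilyl)oxy]methyl}-1-(2-iodoethyl)-5,8a-dimethyl-2-methylidene-1,2,4a,5,6,7,8,8a-octahydronaphthalene; 25 methyl (2E)-3-{[(trifluoromethyl)sulfonyl]oxy}but-2-enoate
Product: 27 methyl (2E)-5-[(1R,4aS,5S,8aS)-5-{[(tert-butyldiphenylsilyl)oxy]methyl}-5,8a-dimethyl-2-methylidene-1,2,4a,5,6,7,8,8a-octahydronaphthalen-1-yl]-3-methylpent-2-enoate, via alkylzinc iodide 26 (not isolated)
Conditions: Zn dust, LiCl, THF, 40 °C; filtered onto 25, PdCl2(dppf) (5 mol %), THF, rt to 50 °C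
Reagents that add atoms: none
Why: Zinc insertion into the primary C–I bond and Negishi cross-coupling of the alkylzinc iodide with the enol triflate should form the C12–C13 bond with retention of the E geometry, because oxidative addition and reductive elimination at palladium are stereoretentive and the activated triflate couples faster than β-hydride elimination can occur.

Step 18
Reactants: 27 methyl (2E)-5-[(1R,4aS,5S,8aS)-5-{[(tert-butyldiphenylsilyl)oxy]methyl}-5,8a-dimethyl-2-methylidene-1,2,4a,5,6,7,8,8a-octahydronaphthalen-1-yl]-3-methylpent-2-enoate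
Product: 28 methyl (2E)-5-[(1R,4aS,5S,8aS)-5-(hydroxymethyl)-5,8a-dimethyl-2-methylidene-1,2,4a,5,6,7,8,8a-octahydronaphthalen-1-yl]-3-methylpent-2-enoate
Conditions: Bu4NF, AcOH (1:1), THF, rt to 45 °C
Reagents that add atoms: none
Why: Fluoride-induced cleavage of the silicon–oxygen bond (desilylation), buffered with acetic acid, should free the C18 hydroxyl without hydrolysing the methyl ester or isomerising the dienoate.

Step 19
Reactants: 28 methyl (2E)-5-[(1R,4aS,5S,8aS)-5-(hydroxymethyl)-5,8a-dimethyl-2-methylidene-1,2,4a,5,6,7,8,8a-octahydronaphthalen-1-yl]-3-methylpent-2-enoate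
Product: 29 methyl (2E)-5-[(1R,4aS,5S,8aS)-5-(acetoxymethyl)-5,8a-dimethyl-2-methylidene-1,2,4a,5,6,7,8,8a-octahydronaphthalen-1-yl]-3-methylpent-2-enoate (CNP0148290.1)
Conditions: Ac2O, pyridine, DMAP (cat), CH2Cl2, rt
Reagents that add atoms: acetic anhydride, CC(=O)OC(C)=O
Why: DMAP-catalysed acylation of the primary neopentyl alcohol with acetic anhydride (esterification) should give the acetate under conditions that leave every other group untouched.

**Compound list**

1 | 2-methylpropane-1,3-diol | CC(CO)CO | starting material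
2 | 3-[(tert-butyldiphenylsilyl)oxy]-2-methylpropan-1-ol (racemic) | CC(CO)CO[Si](c1ccccc1)(c1ccccc1)C(C)(C)C | intermediate
3 | 3-[(tert-butyldiphenylsilyl)oxy]-2-methylpropanal (racemic) | CC(C=O)CO[Si](c1ccccc1)(c1ccccc1)C(C)(C)C | intermediate
4 | pent-1-en-3-one (ethyl vinyl ketone) | CCC(=O)C=C | starting material
5 | (2R)-2-{[(tert-butyldiphenylsilyl)oxy]methyl}-2-methyl-5-oxoheptanal (Michael adduct, not isolated) | CCC(=O)CC[C@](C)(CO[Si](c1ccccc1)(c1ccccc1)C(C)(C)C)C=O | intermediate
6 | (4S)-4-{[(tert-butyldiphenylsilyl)oxy]methyl}-2,4-dimethylcyclohex-2-en-1-one | O=C1CC[C@](C)(CO[Si](c2ccccc2)(c2ccccc2)C(C)(C)C)C=C1C | intermediate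
7 | allyltrimethylsilane | C=CC[Si](C)(C)C | starting material
8 | trichlorotitanium enolate of the 3-allyl ketone (O–TiCl3 on C1, C1=C10 double bond, allyl on C5 trans to the silyloxymethyl arm; not isolated) | C=CC[C@@H]1[C@@](C)(CO[Si](c2ccccc2)(c2ccccc2)C(C)(C)C)CCC(O[Ti](Cl)(Cl)Cl)=C1C | intermediate
9 | (2R,3R,4S)-4-{[(tert-butyldiphenylsilyl)oxy]methyl}-2-(hydroxymethyl)-2,4-dimethyl-3-(prop-2-en-1-yl)cyclohexan-1-one (allyl trans to both CH2O arms) | C=CC[C@@H]1[C@@](C)(CO[Si](c2ccccc2)(c2ccccc2)C(C)(C)C)CCC(=O)[C@@]1(C)CO | intermediate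
10 | 4-methylbenzenesulfonohydrazone of ketone 9 (C=N geometry not defined) | C=CC[C@@H]1[C@@](C)(CO[Si](c2ccccc2)(c2ccccc2)C(C)(C)C)CCC(=NNS(=O)(=O)c2ccc(C)cc2)[C@@]1(C)CO | intermediate
11 | [(1R,2S,3S)-3-{[(tert-butyldiphenylsilyl)oxy]methyl}-1,3-dimethyl-2-(prop-2-en-1-yl)cyclohexyl]methanol | C=CC[C@@H]1[C@@](C)(CO[Si](c2ccccc2)(c2ccccc2)C(C)(C)C)CCC[C@@]1(C)CO | intermediate
12 | (1R,2R,3S)-3-{[(tert-butyldiphenylsilyl)oxy]methyl}-1,3-dimethyl-2-(prop-2-en-1-yl)cyclohexane-1-carbaldehyde | C=CC[C@@H]1[C@@](C)(CO[Si](c2ccccc2)(c2ccccc2)C(C)(C)C)CCC[C@@]1(C)C=O | intermediate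
13 | methyl (triphenylphosphoranylidene)acetate | COC(=O)C=P(c1ccccc1)(c1ccccc1)c1ccccc1 | starting material
14 | methyl (2E)-3-[(1S,2S,3S)-3-{[(tert-butyldiphenylsilyl)oxy]methyl}-1,3-dimethyl-2-(prop-2-en-1-yl)cyclohexyl]prop-2-enoate | C=CC[C@@H]1[C@@](C)(CO[Si](c2ccccc2)(c2ccccc2)C(C)(C)C)CCC[C@@]1(C)/C=C/C(=O)OC | intermediate
15 | B-alkyl-9-borabicyclo[3.3.1]nonane from 14 (boron on the terminal carbon; not isolated) | C1CC2CCCC(C1)B2CCC[C@@H]1[C@@](C)(CO[Si](c2ccccc2)(c2ccccc2)C(C)(C)C)CCC[C@@]1(C)/C=C/C(=O)OC | intermediate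
16 | methyl (2E)-3-[(1S,2S,3S)-3-{[(tert-butyldiphenylsilyl)oxy]methyl}-2-(3-hydroxypropyl)-1,3-dimethylcyclohexyl]prop-2-enoate | OCCC[C@@H]1[C@@](C)(CO[Si](c2ccccc2)(c2ccccc2)C(C)(C)C)CCC[C@@]1(C)/C=C/C(=O)OC | intermediate
17 | methyl (2E)-3-[(1S,2S,3S)-3-{[(tert-butyldiphenylsilyl)oxy]methyl}-1,3-dimethyl-2-(3-oxopropyl)cyclohexyl]prop-2-enoate (ring A aldehyde with the E-enoate on C10) | O=CCC[C@@H]1[C@@](C)(CO[Si](c2ccccc2)(c2ccccc2)C(C)(C)C)CCC[C@@]1(C)/C=C/C(=O)OC | intermediate
18 | methyl 2-[(1S,4aS,5S,8aR)-5-{[(tert-butyldiphenylsilyl)oxy]methyl}-5,8a-dimethyl-2-oxodecahydronaphthalen-1-yl]acetate (trans-fused 8-oxo decalin, equatorial C9 arm) | O=C1CC[C@@H]2[C@@](C)(CO[Si](c3ccccc3)(c3ccccc3)C(C)(C)C)CCC[C@@]2(C)[C@@H]1CC(=O)OC | intermediate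
19 | trimethylsilyl enol ether of 18 (C7=C8; not isolated) | C[Si](C)(C)OC1=CC[C@@H]2[C@@](C)(CO[Si](c3ccccc3)(c3ccccc3)C(C)(C)C)CCC[C@@]2(C)[C@@H]1CC(=O)OC | intermediate
20 | methyl 2-[(1S,4aS,5S,8aR)-5-{[(tert-butyldiphenylsilyl)oxy]methyl}-5,8a-dimethyl-2-oxo-1,2,4a,5,6,7,8,8a-octahydronaphthalen-1-yl]acetate (6-en-8-one) | O=C1C=C[C@@H]2[C@@](C)(CO[Si](c3ccccc3)(c3ccccc3)C(C)(C)C)CCC[C@@]2(C)[C@@H]1CC(=O)OC | intermediate
21 | methyl 2-[(1R,4aS,5S,8aS)-5-{[(tert-butyldiphenylsilyl)oxy]methyl}-5,8a-dimethyl-2-methylidene-1,2,4a,5,6,7,8,8a-octahydronaphthalen-1-yl]acetate | C=C1C=C[C@@H]2[C@@](C)(CO[Si](c3ccccc3)(c3ccccc3)C(C)(C)C)CCC[C@@]2(C)[C@@H]1CC(=O)OC | intermediate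
22 | 2-[(1R,4aS,5S,8aS)-5-{[(tert-butyldiphenylsilyl)oxy]methyl}-5,8a-dimethyl-2-methylidene-1,2,4a,5,6,7,8,8a-octahydronaphthalen-1-yl]ethan-1-ol | C=C1C=C[C@@H]2[C@@](C)(CO[Si](c3ccccc3)(c3ccccc3)C(C)(C)C)CCC[C@@]2(C)[C@@H]1CCO | intermediate
23 | (1R,4aS,5S,8aS)-5-{[(tert-butyldiphenylsilyl)oxy]methyl}-1-(2-iodoethyl)-5,8a-dimethyl-2-methylidene-1,2,4a,5,6,7,8,8a-octahydronaphthalene | C=C1C=C[C@@H]2[C@@](C)(CO[Si](c3ccccc3)(c3ccccc3)C(C)(C)C)CCC[C@@]2(C)[C@@H]1CCI | intermediate
24 | methyl 3-oxobutanoate (methyl acetoacetate) | CC(=O)CC(=O)OC | starting material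
25 | methyl (2E)-3-{[(trifluoromethyl)sulfonyl]oxy}but-2-enoate | C/C(OS(=O)(=O)C(F)(F)F)=C\C(=O)OC | intermediate
26 | alkylzinc iodide from 23 (zinc on C12; not isolated) | C=C1C=C[C@@H]2[C@@](C)(CO[Si](c3ccccc3)(c3ccccc3)C(C)(C)C)CCC[C@@]2(C)[C@@H]1CC[Zn]I | intermediate
27 | methyl (2E)-5-[(1R,4aS,5S,8aS)-5-{[(tert-butyldiphenylsilyl)oxy]methyl}-5,8a-dimethyl-2-methylidene-1,2,4a,5,6,7,8,8a-octahydronaphthalen-1-yl]-3-methylpent-2-enoate | C=C1C=C[C@@H]2[C@@](C)(CO[Si](c3ccccc3)(c3ccccc3)C(C)(C)C)CCC[C@@]2(C)[C@@H]1CC/C(C)=C/C(=O)OC | intermediate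
28 | methyl (2E)-5-[(1R,4aS,5S,8aS)-5-(hydroxymethyl)-5,8a-dimethyl-2-methylidene-1,2,4a,5,6,7,8,8a-octahydronaphthalen-1-yl]-3-methylpent-2-enoate | C=C1C=C[C@@H]2[C@@](C)(CO)CCC[C@@]2(C)[C@@H]1CC/C(C)=C/C(=O)OC | intermediate
29 | methyl (2E)-5-[(1R,4aS,5S,8aS)-5-(acetoxymethyl)-5,8a-dimethyl-2-methylidene-1,2,4a,5,6,7,8,8a-octahydronaphthalen-1-yl]-3-methylpent-2-enoate (CNP0148290.1) | C=C1C=C[C@@H]2[C@@](C)(COC(C)=O)CCC[C@@]2(C)[C@@H]1CC/C(C)=C/C(=O)OC | target

**Step count and risks**

Total step count: 19. Longest linear sequence: 18 steps (steps 1–15 and 17–19); step 16 is a one-step branch.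

Steps most likely to fail:

1. Step 11 (ring B closure). The conjugate addition of the Breslow intermediate to C9, which is shielded by quaternary C10, may be too slow; the enolisable aldehyde would then be consumed by aldol or acyloin self-condensation, or the carbene would be held as an unreactive adduct. The fallback sets out from 17 and returns at 18, forming the same C8–C9 bond with an acyl radical in place of the polar acyl donor. Chlorite oxidation of 17 (NaClO2, NaH2PO4, 2-methylbut-2-ene, t-BuOH/H2O) gives the carboxylic acid F1. Diphenyl diselenide and Bu3P convert it into the Se-phenyl selenoester F2. Slow addition of Bu3SnH with AIBN in benzene at 80 °C generates the acyl radical, which closes ring B by 6-exo-trig addition to C9 of the enoate; hydrogen transfer to the ester-stabilised radical and DBU equilibration at C9 then give 18.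

2. Step 4 (C5 and C10). Face discrimination at C5 between the methyl and silyloxymethyl arms of C4 may be insufficient, and protonation or oligomer formation may compete with formaldehyde capture of the hindered titanium enolate. The fallback sets out from 6 and returns at 9. Allylmagnesium bromide with CuBr·SMe2 and Me3SiCl in THF at −78 °C (organocopper conjugate addition with silylation in the same flask, a later and more product-like transition state that should respond more strongly to the size of the C4 arms) gives the trimethylsilyl enol ether F3, whose double bond is fixed between C1 and C10. The isolated enol ether is hydroxymethylated with aqueous formaldehyde and Sc(OTf)3 (Mukaiyama-type aldol in water), formaldehyde again entering anti to the allyl group, to give 9. Any C5 epimer can be removed at F3 or at 9.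

3. Step 3 (C4). Enantiofacial discrimination may be low because the enamine has to tell a methyl group from a CH2OSi arm, and enamine formation from the α-branched aldehyde may be slow. The fallback sets out from 3 and 4 and returns at 6. The annulation is run without chiral control (pyrrolidine, AcOH, then KOH in MeOH) to give the racemic enone F4. Addition of lithiated (S)-N,S-dimethyl-S-phenylsulfoximine to the carbonyl group gives diastereomeric β-hydroxy sulfoximines, which are separated by chromatography or crystallisation into the adducts of the (S)-enone F5 and the adducts of the (R)-enone F6. Heating F5 in toluene reverses the addition and releases enantiopure 6; the sulfoximine is recovered.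

**Further compounds**

F1 | step 11 | 3-[(1S,2S,6S)-configured ring A]propanoic acid: the C8 carboxylic acid corresponding to aldehyde 17 | OC(=O)CC[C@@H]1[C@@](C)(CO[Si](c2ccccc2)(c2ccccc2)C(C)(C)C)CCC[C@@]1(C)/C=C/C(=O)OC
F2 | step 11 | Se-phenyl selenoester of acid F1 | O=C([Se]c2ccccc2)CC[C@@H]1[C@@](C)(CO[Si](c3ccccc3)(c3ccccc3)C(C)(C)C)CCC[C@@]1(C)/C=C/C(=O)OC
F3 | step 4 | trimethylsilyl enol ether of the 3-allyl ketone (C1–OSiMe3, C1=C10, allyl on C5 trans to the silyloxymethyl arm) | C=CC[C@@H]1[C@@](C)(CO[Si](c2ccccc2)(c2ccccc2)C(C)(C)C)CCC(O[Si](C)(C)C)=C1C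
F4 | step 3 | racemic 4-{[(tert-butyldiphenylsilyl)oxy]methyl}-2,4-dimethylcyclohex-2-en-1-one | CC1=CC(C)(CO[Si](c2ccccc2)(c2ccccc2)C(C)(C)C)CCC1=O
F5 | step 3 | β-hydroxy sulfoximine from the (S)-enone and (S)-N,S-dimethyl-S-phenylsulfoximine (both carbinol epimers) | CN=[S@](=O)(CC1(O)CC[C@](C)(CO[Si](c2ccccc2)(c2ccccc2)C(C)(C)C)C=C1C)c1ccccc1
F6 | step 3 | β-hydroxy sulfoximine from the (R)-enone and (S)-N,S-dimethyl-S-phenylsulfoximine (both carbinol epimers) | CN=[S@](=O)(CC1(O)CC[C@@](C)(CO[Si](c2ccccc2)(c2ccccc2)C(C)(C)C)C=C1C)c1ccccc1
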